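**Strategy.** The route rests on reading the tetrasubstituted C8=C9 alkene of ring B, flanked by the quaternary C10, as the residue of an alkyne (labdane numbering). One Diels–Alder reaction between an enantiopure ring A diene, the semicyclic C7=C6–C5=C10 unit of a 2-vinyl-1,3-dimethylcyclohexene that already carries the C4 quaternary centre, and methyl but-2-ynoate closes ring B, creates C10 under control of C4, and places the C8 methyl and a C9 ester handle. Face-selective hydrogenation of C5=C6 then gives the trans-decalin, and the ester handle is extended to the (E)-enoate side chain by dianion alkylation and enol phosphate–cuprate coupling.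

Key step: step 8

Remark on numbering: ring A = C1–C5 and C10; ring B = C5–C10; C17 = methyl on C8; C18 and C19 = methyl and oxygenated carbon on C4; C20 = methyl on C10; C11–C16 = side chain on C9. The target is (4S,5R,10S) with C19 and C20 both on the β face and H5 on the α face.

Assumption: in step 2 the D-valine-derived lithio-enamine is taken to be methylated on the face that gives the (S) quaternary centre under the toluene/HMPA protocol; if this substrate shows the opposite sense, the L-valine auxiliary is used and the rest of the route is unchanged.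

Step 1
Reactants: 1 ethyl 2-oxocyclohexane-1-carboxylate; 2 D-valine tert-butyl ester
Product: 3 ethyl 2-{[(2R)-1-tert-butoxy-3-methyl-1-oxobutan-2-yl]amino}cyclohex-1-ene-1-carboxylate
Conditions: BF3·OEt2 (cat.), toluene, reflux, Dean–Stark
Reagents that add atoms: none
Why: Acid-catalysed enamine condensation of the β-keto ester with the primary amine should give the hydrogen-bonded enamino ester, driven by azeotropic removal of water; no new stereocentre is formed.

Step 2
Reactants: 3 enamino ester
Product: 5 ethyl (1S)-1-methyl-2-oxocyclohexane-1-carboxylate, via methylated imine 4 (not isolated)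
Conditions: LiN(iPr)2, toluene, HMPA (1 equiv), −78 °C; MeI, −78 → −55 °C; then 1 M aq. HCl, rt
Reagents that add atoms: iodomethane CI; water O
Why: Auxiliary-controlled alkylation of a chiral lithio-enamine, in which lithium is chelated by nitrogen and the tert-butyl ester and, in toluene/HMPA, iodomethane enters from the Re face to set the quaternary (S) centre, after which imine hydrolysis should release the keto ester and the auxiliary.

Step 3
Reactants: 5 ethyl (1S)-1-methyl-2-oxocyclohexane-1-carboxylate
Product: 6 ethyl (1S)-1,3-dimethyl-2-oxocyclohexane-1-carboxylate (mixture of C3 epimers)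
Conditions: LiN(iPr)2, THF, −78 °C; MeI, −78 → 0 °C
Reagents that add atoms: iodomethane CI
Why: Kinetic enolate alkylation at the only enolisable position installs the future C20 methyl; the new methine centre forms as a mixture, which is irrelevant because it becomes sp2 in step 4.

Step 4
Reactants: 6 ethyl (1S)-1,3-dimethyl-2-oxocyclohexane-1-carboxylate
Product: 7 ethyl (1S)-1,3-dimethyl-2-{[(trifluoromethyl)sulfonyl]oxy}cyclohex-2-ene-1-carboxylate
Conditions: KN(SiMe3)2, THF, −78 °C; PhNTf2, −78 °C → rt
Reagents that add atoms: N-phenylbis(trifluoromethanesulfonimide) O=S(=O)(N(c1ccccc1)S(=O)(=O)C(F)(F)F)C(F)(F)F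
Why: Enol triflate formation by O-sulfonylation of the enolate, which can only form towards the methyl-bearing carbon, should give a single tetrasubstituted enol triflate with the quaternary centre untouched.

Step 5
Reactants: 7 enol triflate
Product: 8 ethyl (1S)-2-ethenyl-1,3-dimethylcyclohex-2-ene-1-carboxylate
Conditions: Bu3SnCH=CH2, Pd(PPh3)4 (5 mol %), LiCl, THF, reflux
Reagents that add atoms: tributyl(vinyl)stannane C=C[Sn](CCCC)(CCCC)CCCC
Why: Stille cross-coupling of the vinyl triflate with the vinylstannane under zerovalent palladium catalysis should give the semicyclic 1,3-diene; no stereocentre is formed.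

Step 6
Reactants: 8 diene ester
Product: 9 [(1S)-2-ethenyl-1,3-dimethylcyclohex-2-en-1-yl]methanol
Conditions: LiAlH4, Et2O, 0 °C → rt
Reagents that add atoms: none
Why: Hydride reduction of the ester gives the neopentyl primary alcohol, the unactivated diene being inert to LiAlH4.

Step 7
Reactants: 9 diene alcohol
Product: 10 tert-butyl{[(1S)-2-ethenyl-1,3-dimethylcyclohex-2-en-1-yl]methoxy}diphenylsilane
Conditions: t-BuPh2SiCl, imidazole, DMF, rt → 40 °C
Reagents that add atoms: tert-butyl(chloro)diphenylsilane CC(C)(C)[Si](Cl)(c1ccccc1)c1ccccc1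
Why: Silylation of the primary alcohol installs a bulky, robust group that differentiates the two faces of the diene and survives the Lewis acid, hydride, enolate and cuprate steps.

Step 8
Reactants: 10 silyl-protected diene; 11 methyl but-2-ynoate
Product: 12 methyl (5S,8aS)-5-{[tert-butyl(diphenyl)silyl]oxymethyl}-2,5,8a-trimethyl-3,5,6,7,8,8a-hexahydronaphthalene-1-carboxylate
Conditions: 11 (3 equiv), EtAlCl2 (30 mol %), CH2Cl2, −40 → 0 °C
Reagents that add atoms: none
Why: Lewis-acid-accelerated, asynchronous normal-electron-demand Diels–Alder reaction of the s-cis diene C7=C6–C5=C10 with the aluminium-bound ynoate should form C7–C8 and C9–C10 in one operation. The closest known reaction type is the cycloaddition of 2,6,6-trisubstituted 1-vinylcyclohexenes with acetylenic esters used to build drimane-type decalins. Ring B is closed as a six-membered ring by suprafacial intermolecular [4+2] annulation onto ring A, leaving the C8=C9 and C5=C6 double bonds of a 1,4-cyclohexadiene. Regioselectivity is needed and is secured by the polarisation of both partners: the unhindered, most nucleophilic terminus C7 bonds to the β-carbon of the ynoate, which carries the C17 methyl, so the ester-bearing C9 closes onto the fully substituted C10. The new stereocentre C10 is controlled by the quaternary C4: the bulky silyloxymethyl arm sits pseudoaxial on the β face of the half-chair, the dienophile adds to the α face, and the C20 methyl is pushed syn to C19, giving (S) at C10. The 1,4-diene cannot aromatise because C10 is quaternary.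

Step 9
Reactants: 12 Diels–Alder adduct
Product: 13 methyl (4aR,5S,8aS)-5-{[tert-butyl(diphenyl)silyl]oxymethyl}-2,5,8a-trimethyl-3,4,4a,5,6,7,8,8a-octahydronaphthalene-1-carboxylate
Conditions: H2 (4 atm), 10% Pd/C, EtOAc, rt
Reagents that add atoms: none
Why: Heterogeneous catalytic hydrogenation should reduce the trisubstituted C5=C6 bond in preference to the tetrasubstituted, ester-conjugated C8=C9 bond, and hydrogen is delivered to the α face because the β face carries both the C20 methyl and the silyloxymethyl arm, setting C5 (R) and the trans ring fusion.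

Step 10
Reactants: 13 trans-decalin enoate
Product: 14 [(4aR,5S,8aS)-5-{[tert-butyl(diphenyl)silyl]oxymethyl}-2,5,8a-trimethyl-3,4,4a,5,6,7,8,8a-octahydronaphthalen-1-yl]methanol
Conditions: iBu2AlH (2.5 equiv), CH2Cl2, −78 → 0 °C
Reagents that add atoms: none
Why: Aluminium hydride 1,2-reduction of the hindered unsaturated ester gives the C11 allylic alcohol without touching the silyl ether or any stereocentre.

Step 11
Reactants: 14 allylic alcohol
Product: 15 tert-butyl{[(1S,4aS,8aR)-5-(bromomethyl)-1,4a,6-trimethyl-1,2,3,4,4a,7,8,8a-octahydronaphthalen-1-yl]methoxy}diphenylsilane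
Conditions: CBr4, PPh3, CH2Cl2, 0 °C
Reagents that add atoms: carbon tetrabromide BrC(Br)(Br)Br
Why: The Appel reaction converts the primary allylic alcohol into the primary allylic bromide under neutral conditions, the tetrasubstituted alkene position being retained.

Step 12
Reactants: 15 allylic bromide; 16 methyl acetoacetate
Product: 17 methyl 5-[(4aR,5S,8aS)-5-{[tert-butyl(diphenyl)silyl]oxymethyl}-2,5,8a-trimethyl-3,4,4a,5,6,7,8,8a-octahydronaphthalen-1-yl]-3-oxopentanoate
Conditions: 16, NaH, THF, 0 °C; n-BuLi, 0 °C; then 15, 0 °C → rt; 1 M aq. HCl quench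
Reagents that add atoms: none
Why: γ-Alkylation of the acetoacetate dianion, whose terminal carbanion is the more reactive site, should displace the allylic bromide by SN2 and deliver the β-keto ester containing C12–C15.

Step 13
Reactants: 17 β-keto ester
Product: 18 methyl (2Z)-3-[(diethoxyphosphoryl)oxy]-5-[(4aR,5S,8aS)-5-{[tert-butyl(diphenyl)silyl]oxymethyl}-2,5,8a-trimethyl-3,4,4a,5,6,7,8,8a-octahydronaphthalen-1-yl]pent-2-enoate
Conditions: NaH, Et2O, 0 °C; ClP(O)(OEt)2, 0 °C → rt
Reagents that add atoms: diethyl chlorophosphate CCOP(=O)(Cl)OCC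
Why: O-Phosphorylation of the chelated sodium enolate of the β-keto ester should give the (Z)-enol phosphate, because the sodium chelate holds the enolate oxygen cis to the ester.

Step 14
Reactants: 18 (Z)-enol phosphate
Product: 19 methyl (2E)-5-[(4aR,5S,8aS)-5-{[tert-butyl(diphenyl)silyl]oxymethyl}-2,5,8a-trimethyl-3,4,4a,5,6,7,8,8a-octahydronaphthalen-1-yl]-3-methylpent-2-enoate
Conditions: Me2CuLi (from MeLi and CuI, Et2O, 0 °C), Et2O, −78 → −45 °C
Reagents that add atoms: lithium dimethylcuprate [Li+].C[Cu-]C
Why: Cuprate coupling by addition–elimination at the β-phosphoryloxy enoate replaces the phosphate by methyl with retention of alkene geometry, so the (Z)-enol phosphate should give the (E)-3-methyl enoate.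

Step 15
Reactants: 19 silyl-protected (E)-enoate
Product: 20 methyl (2E)-5-[(4aR,5S,8aS)-5-(hydroxymethyl)-2,5,8a-trimethyl-3,4,4a,5,6,7,8,8a-octahydronaphthalen-1-yl]-3-methylpent-2-enoate
Conditions: Bu4NF, THF, rt → 45 °C
Reagents that add atoms: none
Why: Fluoride-mediated desilylation frees the C19 alcohol, the enoate and the tetrasubstituted alkene being inert.

Step 16
Reactants: 20 C19 alcohol
Product: 21 methyl (2E)-5-[(4aR,5S,8aS)-5-(acetoxymethyl)-2,5,8a-trimethyl-3,4,4a,5,6,7,8,8a-octahydronaphthalen-1-yl]-3-methylpent-2-enoate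
Conditions: Ac2O, pyridine, DMAP (cat.), CH2Cl2, rt
Reagents that add atoms: acetic anhydride CC(=O)OC(C)=O
Why: Nucleophile-catalysed acylation of the hindered neopentyl alcohol should give the acetate, which is the target.

**Compound list**

1 | ethyl 2-oxocyclohexane-1-carboxylate | CCOC(=O)C1CCCCC1=O | starting material
2 | D-valine tert-butyl ester | CC(C)[C@@H](N)C(=O)OC(C)(C)C | starting material
3 | ethyl 2-{[(2R)-1-tert-butoxy-3-methyl-1-oxobutan-2-yl]amino}cyclohex-1-ene-1-carboxylate | CCOC(=O)C1=C(N[C@H](C(C)C)C(=O)OC(C)(C)C)CCCC1 | intermediate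
4 | ethyl (1S)-2-{[(2R)-1-tert-butoxy-3-methyl-1-oxobutan-2-yl]imino}-1-methylcyclohexane-1-carboxylate (methylated imine, not isolated) | CCOC(=O)[C@@]1(C)CCCCC1=N[C@H](C(C)C)C(=O)OC(C)(C)C | intermediate
5 | ethyl (1S)-1-methyl-2-oxocyclohexane-1-carboxylate | CCOC(=O)[C@@]1(C)CCCCC1=O | intermediate
6 | ethyl (1S)-1,3-dimethyl-2-oxocyclohexane-1-carboxylate (C3 epimers) | CCOC(=O)[C@@]1(C)CCCC(C)C1=O | intermediate
7 | ethyl (1S)-1,3-dimethyl-2-{[(trifluoromethyl)sulfonyl]oxy}cyclohex-2-ene-1-carboxylate | CCOC(=O)[C@@]1(C)CCCC(C)=C1OS(=O)(=O)C(F)(F)F | intermediate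
8 | ethyl (1S)-2-ethenyl-1,3-dimethylcyclohex-2-ene-1-carboxylate | CCOC(=O)[C@@]1(C)CCCC(C)=C1C=C | intermediate
9 | [(1S)-2-ethenyl-1,3-dimethylcyclohex-2-en-1-yl]methanol | OC[C@@]1(C)CCCC(C)=C1C=C | intermediate
10 | tert-butyl{[(1S)-2-ethenyl-1,3-dimethylcyclohex-2-en-1-yl]methoxy}diphenylsilane | CC(C)(C)[Si](OC[C@@]1(C)CCCC(C)=C1C=C)(c1ccccc1)c1ccccc1 | intermediate
11 | methyl but-2-ynoate | CC#CC(=O)OC | starting material
12 | methyl (5S,8aS)-5-{[tert-butyl(diphenyl)silyl]oxymethyl}-2,5,8a-trimethyl-3,5,6,7,8,8a-hexahydronaphthalene-1-carboxylate | COC(=O)C1=C(C)CC=C2[C@@](C)(CO[Si](c3ccccc3)(c3ccccc3)C(C)(C)C)CCC[C@]12C | intermediate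
13 | methyl (4aR,5S,8aS)-5-{[tert-butyl(diphenyl)silyl]oxymethyl}-2,5,8a-trimethyl-3,4,4a,5,6,7,8,8a-octahydronaphthalene-1-carboxylate | COC(=O)C1=C(C)CC[C@H]2[C@@](C)(CO[Si](c3ccccc3)(c3ccccc3)C(C)(C)C)CCC[C@]12C | intermediate
14 | [(4aR,5S,8aS)-5-{[tert-butyl(diphenyl)silyl]oxymethyl}-2,5,8a-trimethyl-3,4,4a,5,6,7,8,8a-octahydronaphthalen-1-yl]methanol | OCC1=C(C)CC[C@H]2[C@@](C)(CO[Si](c3ccccc3)(c3ccccc3)C(C)(C)C)CCC[C@]12C | intermediate
15 | tert-butyl{[(1S,4aS,8aR)-5-(bromomethyl)-1,4a,6-trimethyl-1,2,3,4,4a,7,8,8a-octahydronaphthalen-1-yl]methoxy}diphenylsilane | BrCC1=C(C)CC[C@H]2[C@@](C)(CO[Si](c3ccccc3)(c3ccccc3)C(C)(C)C)CCC[C@]12C | intermediate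
16 | methyl acetoacetate | COC(=O)CC(C)=O | starting material
17 | methyl 5-[(4aR,5S,8aS)-5-{[tert-butyl(diphenyl)silyl]oxymethyl}-2,5,8a-trimethyl-3,4,4a,5,6,7,8,8a-octahydronaphthalen-1-yl]-3-oxopentanoate | COC(=O)CC(=O)CCC1=C(C)CC[C@H]2[C@@](C)(CO[Si](c3ccccc3)(c3ccccc3)C(C)(C)C)CCC[C@]12C | intermediate
18 | methyl (2Z)-3-[(diethoxyphosphoryl)oxy]-5-[(4aR,5S,8aS)-5-{[tert-butyl(diphenyl)silyl]oxymethyl}-2,5,8a-trimethyl-3,4,4a,5,6,7,8,8a-octahydronaphthalen-1-yl]pent-2-enoate | COC(=O)/C=C(\OP(=O)(OCC)OCC)CCC1=C(C)CC[C@H]2[C@@](C)(CO[Si](c3ccccc3)(c3ccccc3)C(C)(C)C)CCC[C@]12C | intermediate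
19 | methyl (2E)-5-[(4aR,5S,8aS)-5-{[tert-butyl(diphenyl)silyl]oxymethyl}-2,5,8a-trimethyl-3,4,4a,5,6,7,8,8a-octahydronaphthalen-1-yl]-3-methylpent-2-enoate | COC(=O)/C=C(\C)CCC1=C(C)CC[C@H]2[C@@](C)(CO[Si](c3ccccc3)(c3ccccc3)C(C)(C)C)CCC[C@]12C | intermediate
20 | methyl (2E)-5-[(4aR,5S,8aS)-5-(hydroxymethyl)-2,5,8a-trimethyl-3,4,4a,5,6,7,8,8a-octahydronaphthalen-1-yl]-3-methylpent-2-enoate | COC(=O)/C=C(\C)CCC1=C(C)CC[C@H]2[C@@](C)(CO)CCC[C@]12C | intermediate
21 | methyl (2E)-5-[(4aR,5S,8aS)-5-(acetoxymethyl)-2,5,8a-trimethyl-3,4,4a,5,6,7,8,8a-octahydronaphthalen-1-yl]-3-methylpent-2-enoate (methyl 19-acetoxylabda-8,13E-dien-15-oate) | COC(=O)/C=C(\C)CCC1=C(C)CC[C@H]2[C@@](C)(COC(C)=O)CCC[C@]12C | target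

**Step count.** Total: 16 steps. Longest linear sequence: 16 steps (1 → 21).

**Steps most likely to fail**

1. Step 8 (Diels–Alder). The cycloaddition at the fully substituted diene terminus may be outrun by Lewis-acid-induced ionisation and isomerisation of the diene, or by collapse of the polarised intermediate at C6 instead of C10 (four-membered ring). Facial discrimination by the silyloxymethyl arm may also be incomplete, so that the C10 epimer has to be removed. Fallback, setting out from 10 and coming back at 12: the diene 10 is heated without Lewis acid (toluene, 80–100 °C) with the much more reactive dienophile methyl 3-bromoprop-2-ynoate F1 (made from methyl propiolate with N-bromosuccinimide and catalytic AgNO3 in acetone). This should give, with the same regiochemistry, methyl (5S,8aS)-2-bromo-5-{[tert-butyl(diphenyl)silyl]oxymethyl}-5,8a-dimethyl-3,5,6,7,8,8a-hexahydronaphthalene-1-carboxylate F2. Addition–elimination of Me2CuLi (Et2O, −78 → 0 °C) at the β-bromo enoate then installs the C17 methyl and gives 12.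

2. Step 9 (hydrogenation). Hydrogen delivery to the shielded trisubstituted C5=C6 bond may be slow on the metal surface, which would allow double-bond migration within the 1,4-diene or partial delivery from the β face (cis fusion). Fallback, setting out from 12 and coming back at 13: radical hydrogen-atom-transfer hydrogenation (Mn(dpm)3 cat., PhSiH3, t-BuOOH, i-PrOH, rt). A hydrogen atom adds to C6 and the tertiary C5 radical is quenched on the open α face, which gives the thermodynamically preferred trans-decalin 13 directly. No new compound is made on this way (entry F0).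

3. Step 12 (dianion alkylation). The strongly basic dianion may take a proton from the allylic bromide (1,4-elimination to an exocyclic diene) or undergo halogen–metal exchange instead of displacing bromide at the hindered C11. Fallback, setting out from 15 and coming back at 19: the bromide 15 is alkylated with the far less basic sodium enolate of methyl acetoacetate 16 (NaH, THF/DMF, rt) at its central carbon to give methyl 2-acetyl-3-[(4aR,5S,8aS)-5-{[tert-butyl(diphenyl)silyl]oxymethyl}-2,5,8a-trimethyl-3,4,4a,5,6,7,8,8a-octahydronaphthalen-1-yl]propanoate F3. Krapcho dealkoxycarbonylation (LiCl, wet DMSO, 150 °C) gives the methyl ketone 4-[(4aR,5S,8aS)-5-{[tert-butyl(diphenyl)silyl]oxymethyl}-2,5,8a-trimethyl-3,4,4a,5,6,7,8,8a-octahydronaphthalen-1-yl]butan-2-one F4. Horner–Wadsworth–Emmons olefination with trimethyl phosphonoacetate (NaH, THF, 0 °C → rt) should give 19 as the major isomer, and the minor methyl (2Z)-5-[(4aR,5S,8aS)-5-{[tert-butyl(diphenyl)silyl]oxymethyl}-2,5,8a-trimethyl-3,4,4a,5,6,7,8,8a-octahydronaphthalen-1-yl]-3-methylpent-2-enoate F5 is removed by chromatography.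

**Further compounds**

F1 | step 8 | methyl 3-bromoprop-2-ynoate | COC(=O)C#CBr
F2 | step 8 | methyl (5S,8aS)-2-bromo-5-{[tert-butyl(diphenyl)silyl]oxymethyl}-5,8a-dimethyl-3,5,6,7,8,8a-hexahydronaphthalene-1-carboxylate | COC(=O)C1=C(Br)CC=C2[C@@](C)(CO[Si](c3ccccc3)(c3ccccc3)C(C)(C)C)CCC[C@]12C
F0 | step 9 | none | none
F3 | step 12 | methyl 2-acetyl-3-[(4aR,5S,8aS)-5-{[tert-butyl(diphenyl)silyl]oxymethyl}-2,5,8a-trimethyl-3,4,4a,5,6,7,8,8a-octahydronaphthalen-1-yl]propanoate | COC(=O)C(CC1=C(C)CC[C@H]2[C@@](C)(CO[Si](c3ccccc3)(c3ccccc3)C(C)(C)C)CCC[C@]12C)C(C)=O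
F4 | step 12 | 4-[(4aR,5S,8aS)-5-{[tert-butyl(diphenyl)silyl]oxymethyl}-2,5,8a-trimethyl-3,4,4a,5,6,7,8,8a-octahydronaphthalen-1-yl]butan-2-one | CC(=O)CCC1=C(C)CC[C@H]2[C@@](C)(CO[Si](c3ccccc3)(c3ccccc3)C(C)(C)C)CCC[C@]12C
F5 | step 12 | methyl (2Z)-5-[(4aR,5S,8aS)-5-{[tert-butyl(diphenyl)silyl]oxymethyl}-2,5,8a-trimethyl-3,4,4a,5,6,7,8,8a-octahydronaphthalen-1-yl]-3-methylpent-2-enoate | COC(=O)/C=C(/C)CCC1=C(C)CC[C@H]2[C@@](C)(CO[Si](c3ccccc3)(c3ccccc3)C(C)(C)C)CCC[C@]12C
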